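**Plan**
1. Retrosynthetic cuts, in order. First the three phenol O–allyl bonds and a helper bond C3–CO2allyl, which stands on C3 in place of H. Then O1–C8a together with C2–C3, which releases formaldehyde and opens ring C to the acyclic 2-fluoroaryl beta-keto ester 11. Then C3–C4 (Claisen). Last, C1'–CH2 and C5'–geranyl, back to symmetric 4,6-diiodoresorcinol.
2. Enabling feature. In ring A, C8a is ortho to the C4 carbonyl, so O=C4–C4a=C8a is a vinylogous acyl unit. With fluorine on C8a it accepts an alkoxide by addition–elimination. C3 lies between ring B, C4=O and the helper ester, so carbonate is enough for it to pick up CH2O.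
3. Forward order. Ring B is dressed (allyl ethers, geranyl, CH2CO2allyl) and joined to the ring A ester at C3–C4. Ring C is then closed in one flask, with both C2 and O1 coming from formaldehyde.
4. Stereochemistry. C3 stays quaternary, racemic and non-enolisable until the last flask. There a palladium-catalysed decarboxylative protonation under a chiral phosphinooxazoline sets (3R) in a weakly acidic medium, and the same zerovalent palladium chemistry removes the allyl ethers. The E olefin comes with geranyl bromide.

Key step: step 6

Remark: isoflavanone numbering is used (O1, C2, C3, C4, C4a, C5–C8, C8a; ring B C1'–C6'). Geranyl means (2E)-3,7-dimethylocta-2,6-dien-1-yl.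
Assumption: C3 of the target is R (C4 > C2 > C1' > H). The (S)-phosphinooxazoline/Meldrum's acid pair is taken to give this sense. In this reaction type the sense changes with the ligand antipode and with the proton donor, so the (R)-ligand is used if a first run shows the opposite.

Step 1
Reactants: 1 4,6-diiodoresorcinol
Product: 2 1,5-diiodo-2,4-bis(allyloxy)benzene
Conditions: allyl bromide (2.4 equiv), K2CO3 (3 equiv), DMF, 40 °C
Reagents that add atoms: allyl bromide, C=CCBr
Why: Williamson ether synthesis on the two equivalent phenols should give a base- and Grignard-stable diether whose allyl groups can later be removed under near-neutral conditions.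

Step 2
Reactants: 2 1,5-diiodo-2,4-bis(allyloxy)benzene; 3 geranyl bromide
Product: 5 1-geranyl-5-iodo-2,4-bis(allyloxy)benzene, via arylmagnesium chloride 4 (not isolated)
Conditions: iPrMgCl·LiCl (1.05 equiv), THF, −20 °C; then Li2CuCl4 (5 mol %), 3 (1.2 equiv), −20 → 0 °C
Reagents that add atoms: none
Why: Iodine–magnesium exchange should stop after one of the two equivalent iodides because the first carbanion deactivates the ring, and the copper-catalysed Grignard–allyl halide coupling (Kochi type) should occur at the primary carbon of 3 with the E olefin retained, since the other allyl terminus is fully substituted.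

Step 3
Reactants: 5 1-geranyl-5-iodo-2,4-bis(allyloxy)benzene; 6 allyl acetoacetate
Product: 8 allyl [2,4-bis(allyloxy)-5-geranylphenyl]acetate, via aryl acetoacetate 7 (not isolated)
Conditions: CuI (20 mol %), L-proline (40 mol %), Cs2CO3 (3 equiv), DMSO, 50 °C; then allyl alcohol (5 equiv), 85 °C
Reagents that add atoms: none
Why: Hurtley-type copper-catalysed arylation of the acetoacetate enolate by the aryl iodide, followed in the same flask by retro-Claisen transfer of the acetyl group to allyl alcohol, is a palladium-free route to the arylacetate that leaves every allyl group untouched.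

Step 4
Reactants: 9 2-fluoro-4-hydroxybenzoic acid
Product: 10 allyl 4-(allyloxy)-2-fluorobenzoate
Conditions: allyl bromide (2.4 equiv), K2CO3 (3 equiv), DMF, 40 °C
Reagents that add atoms: allyl bromide, C=CCBr
Why: One Williamson/carboxylate alkylation protects the phenol and turns the acid into the ester electrophile for step 5, the aryl fluoride being inert at this temperature.

Step 5
Reactants: 8 allyl [2,4-bis(allyloxy)-5-geranylphenyl]acetate; 10 allyl 4-(allyloxy)-2-fluorobenzoate
Product: 11 allyl 3-[4-(allyloxy)-2-fluorophenyl]-2-[2,4-bis(allyloxy)-5-geranylphenyl]-3-oxopropanoate (racemic, keto/enol)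
Conditions: 8, LiHMDS (2.3 equiv), THF, −78 °C; then 10, −78 → −10 °C; AcOH quench
Reagents that add atoms: none
Why: Crossed Claisen condensation of the fully preformed arylacetate enolate with the non-enolisable, fluorine-activated benzoate is driven by deprotonation of the product by the second equivalent of base, and the temperature stays below that of the [3,3] shift of allyl ester enolates.

Step 6
Reactants: 11 allyl 3-[4-(allyloxy)-2-fluorophenyl]-2-[2,4-bis(allyloxy)-5-geranylphenyl]-3-oxopropanoate
Product: 13 allyl 7-(allyloxy)-3-[2,4-bis(allyloxy)-5-geranylphenyl]-4-oxochromane-3-carboxylate (racemic), via hydroxymethyl keto ester 12 (not isolated)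
Conditions: (CH2O)n (3 equiv), dry K2CO3 (2 equiv), DMF, 20 → 60 °C
Reagents that add atoms: formaldehyde (fed as paraformaldehyde), C=O
Why: Carbonate removes the doubly activated C3–H of 11 and the enolate adds through carbon to formaldehyde (aldol hydroxymethylation), which makes C2–C3, makes C3 quaternary and restores the C4 ketone in 12; the alkoxide O1 then adds to C8a, the fluorine-bearing carbon ortho to C4=O (O=C4–C4a=C8a–F is a vinylogous acyl fluoride), giving a Meisenheimer anion delocalised into the C4 carbonyl, and loss of fluoride closes ring C. The closest known reaction types are the hydroxymethylation of 2-substituted beta-keto esters and the domino addition/SNAr annulations of 2-fluoroaryl ketones, including the closure of 3-hydroxy-1-(2-fluorophenyl) ketones to chroman-4-ones. Ring C closes by a 6-endo-trig addition–elimination on the C4a=C8a bond, helped by the geminal substitution at C3. The new quaternary C3 is formed as a racemate on purpose, because step 7 flattens it to the enolate. The step needs C- over O-hydroxymethylation, ring closure over acyl transfer (O1 onto C4, four-membered, retro-Claisen) and no dehydration: both additions to formaldehyde are reversible and only the C-adduct carries the ketone that activates C8a, the six-membered closure is strain-free and ends in irreversible loss of fluoride, and the ester on C3 removes the proton that would allow E1cB loss of water, enolisation of C4=O (which would switch off C8a) or a second hydroxymethylation. The 7-allyloxy group is meta to C8a and so does not push electron density onto the carbon under attack.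

Step 7
Reactants: 13 allyl 7-(allyloxy)-3-[2,4-bis(allyloxy)-5-geranylphenyl]-4-oxochromane-3-carboxylate
Product: 15 (3R)-7,2',4'-trihydroxy-5'-geranylisoflavanone (target), via tri-O-allyl isoflavanone 14 (not isolated)
Conditions: Pd2(dba)3 (5 mol %), (S)-(CF3)3-t-BuPHOX [(S)-2-{2-[bis(4-trifluoromethylphenyl)phosphino]-5-(trifluoromethyl)phenyl}-4-tert-butyl-4,5-dihydrooxazole] (12.5 mol %), Meldrum's acid (8 equiv), 1,4-dioxane, 20 °C; then Pd(PPh3)4 (5 mol %), 35 °C; base-free work-up
Reagents that add atoms: none
Why: Zerovalent palladium ionises the allyl ester, the carboxylate loses CO2 and the enolate held in the chiral pocket of the phosphinooxazoline complex is protonated on one face by Meldrum's acid (decarboxylative asymmetric protonation, a reaction type established on allyl 3-aryl-4-oxochroman-3-carboxylates bearing ortho-alkoxyaryl groups) to set (3R) in 14, after which Tsuji–Trost ionisation of the three aryl allyl ethers, with the same C–H acid as allyl acceptor, frees the phenols in a medium too weakly acidic and too weakly basic to enolise C3, cyclise the geranyl phenol or dehydrate the 2'-hydroxy ketone.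

**Compound list**
1 | 4,6-diiodoresorcinol | Oc1cc(O)c(I)cc1I | starting material
2 | 1,5-diiodo-2,4-bis(allyloxy)benzene | C=CCOc1cc(OCC=C)c(I)cc1I | intermediate
3 | geranyl bromide, (2E)-1-bromo-3,7-dimethylocta-2,6-diene | CC(C)=CCC/C(C)=C/CBr | starting material
4 | [5-iodo-2,4-bis(allyloxy)phenyl]magnesium chloride | C=CCOc1cc(OCC=C)c([Mg]Cl)cc1I | intermediate
5 | 1-geranyl-5-iodo-2,4-bis(allyloxy)benzene | CC(C)=CCC/C(C)=C/Cc1cc(I)c(OCC=C)cc1OCC=C | intermediate
6 | allyl acetoacetate | CC(=O)CC(=O)OCC=C | starting material
7 | allyl 2-[2,4-bis(allyloxy)-5-geranylphenyl]-3-oxobutanoate | CC(C)=CCC/C(C)=C/Cc1cc(C(C(C)=O)C(=O)OCC=C)c(OCC=C)cc1OCC=C | intermediate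
8 | allyl [2,4-bis(allyloxy)-5-geranylphenyl]acetate | CC(C)=CCC/C(C)=C/Cc1cc(CC(=O)OCC=C)c(OCC=C)cc1OCC=C | intermediate
9 | 2-fluoro-4-hydroxybenzoic acid | OC(=O)c1ccc(O)cc1F | starting material
10 | allyl 4-(allyloxy)-2-fluorobenzoate | C=CCOC(=O)c1ccc(OCC=C)cc1F | intermediate
11 | allyl 3-[4-(allyloxy)-2-fluorophenyl]-2-[2,4-bis(allyloxy)-5-geranylphenyl]-3-oxopropanoate (racemic) | CC(C)=CCC/C(C)=C/Cc1cc(C(C(=O)OCC=C)C(=O)c2ccc(OCC=C)cc2F)c(OCC=C)cc1OCC=C | intermediate
12 | allyl 2-[4-(allyloxy)-2-fluorobenzoyl]-2-[2,4-bis(allyloxy)-5-geranylphenyl]-3-hydroxypropanoate (racemic) | CC(C)=CCC/C(C)=C/Cc1cc(C(CO)(C(=O)OCC=C)C(=O)c2ccc(OCC=C)cc2F)c(OCC=C)cc1OCC=C | intermediate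
13 | allyl 7-(allyloxy)-3-[2,4-bis(allyloxy)-5-geranylphenyl]-4-oxochromane-3-carboxylate (racemic) | CC(C)=CCC/C(C)=C/Cc1cc(C2(C(=O)OCC=C)COc3cc(OCC=C)ccc3C2=O)c(OCC=C)cc1OCC=C | intermediate
14 | (3R)-7-(allyloxy)-3-[2,4-bis(allyloxy)-5-geranylphenyl]chroman-4-one | CC(C)=CCC/C(C)=C/Cc1cc([C@@H]2COc3cc(OCC=C)ccc3C2=O)c(OCC=C)cc1OCC=C | intermediate
15 | (3R)-7-hydroxy-3-[2,4-dihydroxy-5-geranylphenyl]chroman-4-one | CC(C)=CCC/C(C)=C/Cc1cc([C@@H]2COc3cc(O)ccc3C2=O)c(O)cc1O | target

Total step count: 7. Longest linear sequence: 6 (steps 1, 2, 3, 5, 6, 7).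

**Steps most likely to fail**

1. Step 6.
   - What may go wrong: the aroyl group may move from C3 to the new alkoxide (attack of O1 on C4, retro-Claisen), with later loss of the aroate. Adventitious hydroxide may also open the non-enolisable keto ester. Either process may outrun the ring closure.
   - Fallback: it sets out from 11 and returns at 14.
   - Krapcho dealkoxycarbonylation of 11 (LiCl, wet DMSO, 130 °C) should give the deoxybenzoin 1-[4-(allyloxy)-2-fluorophenyl]-2-[2,4-bis(allyloxy)-5-geranylphenyl]ethanone F1.
   - Claisen formylation (HCO2Et, NaH, THF) should give the hydroxymethylene ketone F2.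
   - With K2CO3 in DMF at 80 °C the enolate oxygen of F2 displaces the fluoride on C8a. This is the same ring bond, now made by a vinylogous carboxylate that has no retro-Claisen exit. The product is the tri-O-allyl isoflavone F3.
   - Asymmetric transfer hydrogenation (RuCl[(R,R)-TsDPEN](p-cymene), HCO2H/Et3N) reduces C2=C3 and then the ketone under dynamic kinetic resolution, giving the cis-(3R,4R)-isoflavan-4-ol F4.
   - Buffered Dess–Martin oxidation (NaHCO3, CH2Cl2, 0 °C) gives 14, which is deallylated as in the second half of step 7.

2. Step 7.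
   - What may go wrong: facial selectivity of the protonation may be poor. Causes could be background proton transfer, or early ether cleavage that places a free 2'-phenol next to the enolate. C-allylation of the enolate may also compete.
   - Fallback: it sets out from 13 and returns at 14.
   - Krapcho cleavage of 13 (LiCl, wet DMSO, 130 °C) should give the racemic tri-O-allyl isoflavanone F5.
   - The lability of C3 is then turned to use. Transfer hydrogenation with dynamic kinetic resolution (RuCl[(R,R)-TsDPEN](p-cymene), HCO2H/Et3N) converts both enantiomers into the same cis-(3R,4R)-alcohol F4.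
   - Buffered Dess–Martin oxidation gives 14, and Pd(PPh3)4 with Meldrum's acid then gives 15.

3. Step 3.
   - What may go wrong: the hindered, electron-rich iodide may couple slowly, with protodeiodination, and the ester may be cleaved during deacetylation.
   - Fallback: it sets out from 5 and returns at 8.
   - Iodine–magnesium exchange (iPrMgCl·LiCl, THF, 0 °C) gives [2,4-bis(allyloxy)-5-geranylphenyl]magnesium chloride F6.
   - CuI-catalysed opening of oxirane gives 2-[2,4-bis(allyloxy)-5-geranylphenyl]ethanol F7.
   - Oxidation with TEMPO/PhI(OAc)2 in MeCN–water gives [2,4-bis(allyloxy)-5-geranylphenyl]acetic acid F8.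
   - Allyl bromide and K2CO3 in DMF then give 8.

**Further compounds**
F1 | step 6 | 1-[4-(allyloxy)-2-fluorophenyl]-2-[2,4-bis(allyloxy)-5-geranylphenyl]ethanone | CC(C)=CCC/C(C)=C/Cc1cc(CC(=O)c2ccc(OCC=C)cc2F)c(OCC=C)cc1OCC=C
F2 | step 6 | 1-[4-(allyloxy)-2-fluorophenyl]-2-[2,4-bis(allyloxy)-5-geranylphenyl]-3-hydroxyprop-2-en-1-one | CC(C)=CCC/C(C)=C/Cc1cc(C(=CO)C(=O)c2ccc(OCC=C)cc2F)c(OCC=C)cc1OCC=C
F3 | step 6 | 7-(allyloxy)-3-[2,4-bis(allyloxy)-5-geranylphenyl]chromen-4-one | CC(C)=CCC/C(C)=C/Cc1cc(-c2coc3cc(OCC=C)ccc3c2=O)c(OCC=C)cc1OCC=C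
F4 | step 6 | (3R,4R)-7-(allyloxy)-3-[2,4-bis(allyloxy)-5-geranylphenyl]chroman-4-ol (cis) | CC(C)=CCC/C(C)=C/Cc1cc([C@@H]2COc3cc(OCC=C)ccc3[C@@H]2O)c(OCC=C)cc1OCC=C
F5 | step 7 | racemic 7-(allyloxy)-3-[2,4-bis(allyloxy)-5-geranylphenyl]chroman-4-one | CC(C)=CCC/C(C)=C/Cc1cc(C2COc3cc(OCC=C)ccc3C2=O)c(OCC=C)cc1OCC=C
F6 | step 3 | [2,4-bis(allyloxy)-5-geranylphenyl]magnesium chloride | CC(C)=CCC/C(C)=C/Cc1cc([Mg]Cl)c(OCC=C)cc1OCC=C
F7 | step 3 | 2-[2,4-bis(allyloxy)-5-geranylphenyl]ethanol | CC(C)=CCC/C(C)=C/Cc1cc(CCO)c(OCC=C)cc1OCC=C
F8 | step 3 | [2,4-bis(allyloxy)-5-geranylphenyl]acetic acid | CC(C)=CCC/C(C)=C/Cc1cc(CC(=O)O)c(OCC=C)cc1OCC=C
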